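**Retrosynthetic overview**

1. The route rests on ring B, the benzene C1'–C6' that hangs by C1' from C2 of the pyran ring and carries a free OH at C3' and OMe at C5'. It is made last, from a 3-(chroman-2-yl)cyclobutenone and methoxyacetylene (new bonds C3'–C4' and C5'–C6', C2'–C3' re-formed), so the two meta oxygens arrive already told apart.
2. After the annulation: silylation of the new phenol, Br→Li→Cu exchange and prenylation at C8, fluoride desilylation. The C8 bromine is put on ring A before ring B exists.
3. Cyclobutenone ⇐ dichloroketene [2+2] on the (2S)-2-ethynylchroman, then zinc dechlorination.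
4. Pyran ring (ring C) ⇐ Mitsunobu closure with inversion of an (R)-propargylic alcohol, from asymmetric transfer hydrogenation of an ynone made from 5,7-dihydroxycoumarin (ring A bought) via the dihydro lactone and its Weinreb amide.
5. Ring order: A (bought), C (step 6), B (step 12). Triisopropylsilyl ethers (TIPS = Si(iPr)3) are used throughout, because acetal protecting groups would be cleaved by ZnCl2/acid chloride in the ketene step and fluoride removal spares the ortho-prenyl phenol.

Key step: step 12

Assumption: 5,7-dihydroxycoumarin is taken as purchasable, and in step 5 the (R,R)-catalyst is taken to give the (R)-carbinol by analogy with aryl ketones (alkynyl in the place of aryl); the mirror-image catalyst would be used if the sense proved opposite.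

**Route**

Step 1
Reactants: 1 5,7-dihydroxycoumarin
Product: 2 5,7-bis(triisopropylsilyloxy)coumarin
Conditions: TIPSCl (2.4 equiv), imidazole, DMF, rt
Reagents that add atoms: triisopropylsilyl chloride, CC(C)[Si](Cl)(C(C)C)C(C)C
Why: Imidazole-promoted silylation of both phenols (silyl ether formation) is unambiguous here, and TIPS ethers are chosen because they should outlast ZnCl2 and acid chloride in step 9, where acetal protecting groups would be cleaved, and leave at the end with fluoride instead of acid.

Step 2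
Reactants: 2 5,7-bis(triisopropylsilyloxy)coumarin
Product: 3 5,7-bis(triisopropylsilyloxy)chroman-2-one
Conditions: H2 (3 atm), Pd/C, EtOAc, rt
Reagents that add atoms: none
Why: Heterogeneous hydrogenation over Pd/C saturates the conjugated C3=C4 bond of a coumarin while leaving the arene, the lactone and the silyl ethers untouched.

Step 3
Reactants: 3 5,7-bis(triisopropylsilyloxy)chroman-2-one
Product: 4 3-[2-hydroxy-4,6-bis(triisopropylsilyloxy)phenyl]-N-methoxy-N-methylpropanamide
Conditions: MeNH(OMe)·HCl (2 equiv), iPrMgCl (4 equiv), THF, −20 °C; then 3, −20 → 0 °C; aq NH4Cl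
Reagents that add atoms: N,O-dimethylhydroxylamine hydrochloride, CNOC.Cl
Why: The aryl lactone is a reactive ester that the chloromagnesium amide opens cleanly (Weinreb amide formation by aminolysis), which at the same time frees the phenol oxygen that will become O1 of the chroman.

Step 4
Reactants: 4 3-[2-hydroxy-4,6-bis(triisopropylsilyloxy)phenyl]-N-methoxy-N-methylpropanamide; 5 (trimethylsilyl)acetylene
Product: 7 1-[2-hydroxy-4,6-bis(triisopropylsilyloxy)phenyl]-5-(trimethylsilyl)pent-4-yn-3-one, via lithium acetylide 6 (not isolated)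
Conditions: 5 (3.3 equiv), n-BuLi (3.2 equiv), THF, −78 °C; then 4, −78 → −20 °C; aq NH4Cl
Reagents that add atoms: none
Why: Acylation of a lithium acetylide by a Weinreb amide stops at the ketone because the chelated adduct holds until work-up, the first equivalent of acetylide merely deprotonating the phenol.

Step 5
Reactants: 7 1-[2-hydroxy-4,6-bis(triisopropylsilyloxy)phenyl]-5-(trimethylsilyl)pent-4-yn-3-one
Product: 8 (3R)-1-[2-hydroxy-4,6-bis(triisopropylsilyloxy)phenyl]-5-(trimethylsilyl)pent-4-yn-3-ol
Conditions: RuCl[(R,R)-TsDPEN](p-cymene) (2 mol %), HCO2H/Et3N (5:2), CH2Cl2, rt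
Reagents that add atoms: none
Why: Noyori asymmetric transfer hydrogenation of an alkynyl ketone, in which the alkyne takes the place that the aryl group has in aryl ketones, so that the (R,R)-catalyst should set the carbinol centre as (R) by catalyst control, while the formic acid medium tolerates the free phenol and leaves alkyne and silyl groups alone.

Step 6
Reactants: 8 (3R)-1-[2-hydroxy-4,6-bis(triisopropylsilyloxy)phenyl]-5-(trimethylsilyl)pent-4-yn-3-ol
Product: 9 {[(2S)-5,7-bis(triisopropylsilyloxy)chroman-2-yl]ethynyl}trimethylsilane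
Conditions: PPh3, DIAD, THF, 0 °C → rt
Reagents that add atoms: none
Why: Intramolecular Mitsunobu etherification closes the pyran ring by 6-exo-tet SN2 attack of the phenol on the activated propargylic carbon, so the (R)-carbinol is inverted to the (S)-configured C2.

Step 7
Reactants: 9 {[(2S)-5,7-bis(triisopropylsilyloxy)chroman-2-yl]ethynyl}trimethylsilane
Product: 10 (2S)-2-ethynyl-5,7-bis(triisopropylsilyloxy)chroman
Conditions: K2CO3 (0.2 equiv), MeOH/THF, 0 °C
Reagents that add atoms: none
Why: Methoxide-catalysed protodesilylation of the alkynyl C–Si bond is fast at 0 °C, whereas the hindered aryl TIPS ethers should be attacked far more slowly.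

Step 8
Reactants: 10 (2S)-2-ethynyl-5,7-bis(triisopropylsilyloxy)chroman
Product: 11 (2S)-8-bromo-2-ethynyl-5,7-bis(triisopropylsilyloxy)chroman
Conditions: NBS (1.0 equiv), CH2Cl2, −78 → −20 °C
Reagents that add atoms: N-bromosuccinimide, O=C1CCC(=O)N1Br
Why: Electrophilic aromatic bromination of the triply oxygenated ring A should go to C8 (ortho to O1 and the C7 oxygen, para to the C5 oxygen), as is known for NBS on 5,7-dialkoxyflavans, because C6 is shielded by two TIPS-oxy groups, and doing it now avoids any contest with the electron-rich ring B made later.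

Step 9
Reactants: 11 (2S)-8-bromo-2-ethynyl-5,7-bis(triisopropylsilyloxy)chroman; 12 trichloroacetyl chloride
Product: 14 3-[(2S)-8-bromo-5,7-bis(triisopropylsilyloxy)chroman-2-yl]-4,4-dichlorocyclobut-2-en-1-one, via dichloroketene 13 (not isolated)
Conditions: Zn–Cu couple, 12 (slow addition), Et2O/DME, rt
Reagents that add atoms: none
Why: Dichloroketene from zinc reduction of 12 adds [2+2] to the terminal alkyne with its carbonyl carbon at the CH terminus, the standard entry to 3-substituted 4,4-dichlorocyclobutenones, while DME ties up ZnCl2, the aryl bromide is inert to zinc, and bromine at C8 plus the flanked C6 keep ring A from being acylated.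

Step 10
Reactants: 14 3-[(2S)-8-bromo-5,7-bis(triisopropylsilyloxy)chroman-2-yl]-4,4-dichlorocyclobut-2-en-1-one
Product: 15 3-[(2S)-8-bromo-5,7-bis(triisopropylsilyloxy)chroman-2-yl]cyclobut-2-en-1-one
Conditions: Zn dust, AcOH, TMEDA, EtOH, 0 °C → rt
Reagents that add atoms: none
Why: Zinc in acetic acid buffered by TMEDA removes both chlorines α to the carbonyl (reductive dechlorination) under nearly neutral conditions that should spare the aryl bromide, the silyl ethers and the C2 stereocentre, which sits γ to the enone carbonyl and would be at risk with base.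

Step 11
Reactants: 16 chloroacetaldehyde dimethyl acetal
Product: 18 methoxyacetylene, via sodium methoxyacetylide 17 (not isolated)
Conditions: NaNH2 (3.3 equiv), liquid NH3, −33 °C; then cold sat. aq NaCl, distilled into cold toluene
Reagents that add atoms: none
Why: Sodium amide strips methanol and then HCl from the chloroacetal (twofold β-elimination, the standard alkoxyacetylene preparation) and holds the product as its sodium acetylide until brine protonates it and the low-boiling ynol ether distils out.

Step 12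
Reactants: 15 3-[(2S)-8-bromo-5,7-bis(triisopropylsilyloxy)chroman-2-yl]cyclobut-2-en-1-one; 18 methoxyacetylene
Product: 23 3-[(2S)-8-bromo-5,7-bis(triisopropylsilyloxy)chroman-2-yl]-5-methoxyphenol, via vinylketene 19 (not isolated), via vinylcyclobutenone 20 (not isolated), via dienylketene 21 (not isolated), via cyclohexadienone 22 (not isolated)
Conditions: 18 (3 equiv), toluene, sealed tube, 80 °C (15 added slowly), then 110 °C
Reagents that add atoms: none
Why: On heating, cyclobutenone 15 opens by reversible 4π electrocyclic cleavage of its C1–C4 bond to vinylketene 19, which adds methoxyacetylene in a ketene [2+2] cycloaddition whose regiochemistry is fixed by the polarised ynol ether: the nucleophilic CH carbon bonds to the ketene carbonyl carbon and the oxygen-bearing carbon to the ketene α-carbon, giving 20. A second 4π opening gives dienylketene 21, and ring B is then closed by 6π electrocyclisation (bond between the old carbonyl carbon and the old ring CH2) to dienone 22, which tautomerises irreversibly to phenol 23. This is the Danheiser benzannulation of a 3-alkylcyclobutenone with an alkoxyacetylene; the carbonyl oxygen ends as the free C3' hydroxyl and the alkyne oxygen as the C5' methyl ether, with C1' (the old C3 of the cyclobutenone) meta to both. No stereocentre is formed, and C2 of the chroman, an ether carbon γ to the enone, should be kept because the medium is neutral and aprotic and no base is present to form a dienolate. The chromanyl group, the aryl bromide and the silyl ethers are spectators, and an excess of the ynol ether with slow addition of 15 should keep the vinylketene from dimerising or acylating the product phenol. Methoxyacetylene has no β-hydrogen in its alkyl group, so it cannot fragment to ketene on heating as higher alkoxyacetylenes do.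

Step 13
Reactants: 23 3-[(2S)-8-bromo-5,7-bis(triisopropylsilyloxy)chroman-2-yl]-5-methoxyphenol
Product: 24 (2S)-8-bromo-2-[3-methoxy-5-(triisopropylsilyloxy)phenyl]-5,7-bis(triisopropylsilyloxy)chroman
Conditions: TIPSCl (1.5 equiv), imidazole, DMF, rt
Reagents that add atoms: triisopropylsilyl chloride, CC(C)[Si](Cl)(C(C)C)C(C)C
Why: Imidazole-promoted silylation masks the only acidic proton before the organolithium step and brings all three hydroxyls under one fluoride-labile group.

Step 14
Reactants: 24 (2S)-8-bromo-2-[3-methoxy-5-(triisopropylsilyloxy)phenyl]-5,7-bis(triisopropylsilyloxy)chroman; 25 prenyl bromide (1-bromo-3-methylbut-2-ene)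
Product: 28 (2S)-2-[3-methoxy-5-(triisopropylsilyloxy)phenyl]-8-(3-methylbut-2-en-1-yl)-5,7-bis(triisopropylsilyloxy)chroman, via aryllithium 26 (not isolated), via arylcopper 27 (not isolated)
Conditions: n-BuLi (1.05 equiv), THF, −78 °C; CuBr·SMe2 (1.1 equiv), −78 → −40 °C; 25 (2 equiv), −78 → 0 °C
Reagents that add atoms: none
Why: Bromine–lithium exchange at −78 °C outruns deprotonation and silyl migration, and after transmetalation to copper the aryl group attacks prenyl bromide at its unhindered CH2 (copper-mediated SN2 allylation), giving the linear prenyl group at C8.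

Step 15
Reactants: 28 (2S)-2-[3-methoxy-5-(triisopropylsilyloxy)phenyl]-8-(3-methylbut-2-en-1-yl)-5,7-bis(triisopropylsilyloxy)chroman
Product: 29 3-[(2S)-5,7-dihydroxy-8-(3-methylbut-2-en-1-yl)chroman-2-yl]-5-methoxyphenol
Conditions: Bu4NF (3.6 equiv), AcOH (3.6 equiv), THF, 0 °C → rt, argon
Reagents that add atoms: none
Why: Fluoride cleaves the three aryl Si–O bonds (desilylation) under acetic acid buffering, so no mineral acid that could cyclise the ortho-prenyl phenol to a dimethylchroman or ionise C2 is needed and the electron-rich phenoxides are protonated as they form.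

**Compound list**

1 | 5,7-dihydroxycoumarin | O=C1C=Cc2c(O)cc(O)cc2O1 | starting material
2 | 5,7-bis(triisopropylsilyloxy)coumarin | O=C1C=Cc2c(O[Si](C(C)C)(C(C)C)C(C)C)cc(O[Si](C(C)C)(C(C)C)C(C)C)cc2O1 | intermediate
3 | 5,7-bis(triisopropylsilyloxy)chroman-2-one | O=C1CCc2c(O[Si](C(C)C)(C(C)C)C(C)C)cc(O[Si](C(C)C)(C(C)C)C(C)C)cc2O1 | intermediate
4 | 3-[2-hydroxy-4,6-bis(triisopropylsilyloxy)phenyl]-N-methoxy-N-methylpropanamide | CON(C)C(=O)CCc1c(O)cc(O[Si](C(C)C)(C(C)C)C(C)C)cc1O[Si](C(C)C)(C(C)C)C(C)C | intermediate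
5 | (trimethylsilyl)acetylene | C#C[Si](C)(C)C | starting material
6 | lithium (trimethylsilyl)acetylide, formed in the flask | [Li]C#C[Si](C)(C)C | intermediate
7 | 1-[2-hydroxy-4,6-bis(triisopropylsilyloxy)phenyl]-5-(trimethylsilyl)pent-4-yn-3-one | C[Si](C)(C)C#CC(=O)CCc1c(O)cc(O[Si](C(C)C)(C(C)C)C(C)C)cc1O[Si](C(C)C)(C(C)C)C(C)C | intermediate
8 | (3R)-1-[2-hydroxy-4,6-bis(triisopropylsilyloxy)phenyl]-5-(trimethylsilyl)pent-4-yn-3-ol | C[Si](C)(C)C#C[C@H](O)CCc1c(O)cc(O[Si](C(C)C)(C(C)C)C(C)C)cc1O[Si](C(C)C)(C(C)C)C(C)C | intermediate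
9 | {[(2S)-5,7-bis(triisopropylsilyloxy)chroman-2-yl]ethynyl}trimethylsilane | C[Si](C)(C)C#C[C@@H]1CCc2c(O[Si](C(C)C)(C(C)C)C(C)C)cc(O[Si](C(C)C)(C(C)C)C(C)C)cc2O1 | intermediate
10 | (2S)-2-ethynyl-5,7-bis(triisopropylsilyloxy)chroman | C#C[C@@H]1CCc2c(O[Si](C(C)C)(C(C)C)C(C)C)cc(O[Si](C(C)C)(C(C)C)C(C)C)cc2O1 | intermediate
11 | (2S)-8-bromo-2-ethynyl-5,7-bis(triisopropylsilyloxy)chroman | C#C[C@@H]1CCc2c(O[Si](C(C)C)(C(C)C)C(C)C)cc(O[Si](C(C)C)(C(C)C)C(C)C)c(Br)c2O1 | intermediate
12 | trichloroacetyl chloride | O=C(Cl)C(Cl)(Cl)Cl | starting material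
13 | dichloroketene, formed in the flask | O=C=C(Cl)Cl | intermediate
14 | 3-[(2S)-8-bromo-5,7-bis(triisopropylsilyloxy)chroman-2-yl]-4,4-dichlorocyclobut-2-en-1-one | O=C1C=C([C@@H]2CCc3c(O[Si](C(C)C)(C(C)C)C(C)C)cc(O[Si](C(C)C)(C(C)C)C(C)C)c(Br)c3O2)C1(Cl)Cl | intermediate
15 | 3-[(2S)-8-bromo-5,7-bis(triisopropylsilyloxy)chroman-2-yl]cyclobut-2-en-1-one | O=C1CC([C@@H]2CCc3c(O[Si](C(C)C)(C(C)C)C(C)C)cc(O[Si](C(C)C)(C(C)C)C(C)C)c(Br)c3O2)=C1 | intermediate
16 | chloroacetaldehyde dimethyl acetal (2-chloro-1,1-dimethoxyethane) | COC(CCl)OC | starting material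
17 | sodium methoxyacetylide, formed in the flask | [Na+].[C-]#COC | intermediate
18 | methoxyacetylene | COC#C | intermediate
19 | 3-[(2S)-8-bromo-5,7-bis(triisopropylsilyloxy)chroman-2-yl]buta-1,3-dien-1-one (vinylketene), formed in the flask | O=C=CC(=C)[C@@H]1CCc2c(O[Si](C(C)C)(C(C)C)C(C)C)cc(O[Si](C(C)C)(C(C)C)C(C)C)c(Br)c2O1 | intermediate
20 | 4-{1-[(2S)-8-bromo-5,7-bis(triisopropylsilyloxy)chroman-2-yl]ethenyl}-3-methoxycyclobut-2-en-1-one, ring CH configuration not defined and lost on opening, formed in the flask | O=C1C=C(OC)C1C(=C)[C@@H]2CCc3c(O[Si](C(C)C)(C(C)C)C(C)C)cc(O[Si](C(C)C)(C(C)C)C(C)C)c(Br)c3O2 | intermediate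
21 | (3E)-5-[(2S)-8-bromo-5,7-bis(triisopropylsilyloxy)chroman-2-yl]-3-methoxyhexa-1,3,5-trien-1-one (dienylketene, ketene and vinyl arms cis), formed in the flask | O=C=C/C(OC)=C\C(=C)[C@@H]1CCc2c(O[Si](C(C)C)(C(C)C)C(C)C)cc(O[Si](C(C)C)(C(C)C)C(C)C)c(Br)c2O1 | intermediate
22 | 5-[(2S)-8-bromo-5,7-bis(triisopropylsilyloxy)chroman-2-yl]-3-methoxycyclohexa-2,4-dien-1-one, formed in the flask | O=C1C=C(OC)C=C([C@@H]2CCc3c(O[Si](C(C)C)(C(C)C)C(C)C)cc(O[Si](C(C)C)(C(C)C)C(C)C)c(Br)c3O2)C1 | intermediate
23 | 3-[(2S)-8-bromo-5,7-bis(triisopropylsilyloxy)chroman-2-yl]-5-methoxyphenol | COc1cc(O)cc([C@@H]2CCc3c(O[Si](C(C)C)(C(C)C)C(C)C)cc(O[Si](C(C)C)(C(C)C)C(C)C)c(Br)c3O2)c1 | intermediate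
24 | (2S)-8-bromo-2-[3-methoxy-5-(triisopropylsilyloxy)phenyl]-5,7-bis(triisopropylsilyloxy)chroman | COc1cc(O[Si](C(C)C)(C(C)C)C(C)C)cc([C@@H]2CCc3c(O[Si](C(C)C)(C(C)C)C(C)C)cc(O[Si](C(C)C)(C(C)C)C(C)C)c(Br)c3O2)c1 | intermediate
25 | prenyl bromide (1-bromo-3-methylbut-2-ene) | CC(C)=CCBr | starting material
26 | {(2S)-2-[3-methoxy-5-(triisopropylsilyloxy)phenyl]-5,7-bis(triisopropylsilyloxy)chroman-8-yl}lithium, formed in the flask | COc1cc(O[Si](C(C)C)(C(C)C)C(C)C)cc([C@@H]2CCc3c(O[Si](C(C)C)(C(C)C)C(C)C)cc(O[Si](C(C)C)(C(C)C)C(C)C)c([Li])c3O2)c1 | intermediate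
27 | {(2S)-2-[3-methoxy-5-(triisopropylsilyloxy)phenyl]-5,7-bis(triisopropylsilyloxy)chroman-8-yl}copper, formed in the flask | COc1cc(O[Si](C(C)C)(C(C)C)C(C)C)cc([C@@H]2CCc3c(O[Si](C(C)C)(C(C)C)C(C)C)cc(O[Si](C(C)C)(C(C)C)C(C)C)c([Cu])c3O2)c1 | intermediate
28 | (2S)-2-[3-methoxy-5-(triisopropylsilyloxy)phenyl]-8-(3-methylbut-2-en-1-yl)-5,7-bis(triisopropylsilyloxy)chroman | COc1cc(O[Si](C(C)C)(C(C)C)C(C)C)cc([C@@H]2CCc3c(O[Si](C(C)C)(C(C)C)C(C)C)cc(O[Si](C(C)C)(C(C)C)C(C)C)c(CC=C(C)C)c3O2)c1 | intermediate
29 | 3-[(2S)-5,7-dihydroxy-8-(3-methylbut-2-en-1-yl)chroman-2-yl]-5-methoxyphenol (CNP0173255.1) | COc1cc(O)cc([C@@H]2CCc3c(O)cc(O)c(CC=C(C)C)c3O2)c1 | target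

**Step count**

Total step count: 15.
Longest linear sequence: 14 steps (steps 1–10 and 12–15); step 11 is a one-step side branch.

**Steps most likely to fail**

Step 12 (key annulation). What may go wrong: loss or polymerisation of the volatile ynol ether before the ketene forms, dimerisation of the vinylketene or its capture by the product phenol as an aryl ester, and slow γ-deprotonation that would erode C2. The fallback brings ring B in ready-made; it sets out from 4 and comes back at 24. Purchased 3-bromo-5-methoxyphenol (COc1cc(O)cc(Br)c1) is silylated with TIPSCl and imidazole to (3-bromo-5-methoxyphenoxy)triisopropylsilane F2. Bromine–lithium exchange (n-BuLi, THF, −78 °C) gives [3-methoxy-5-(triisopropylsilyloxy)phenyl]lithium F3, which is added in excess to 4 (the first equivalent deprotonates the phenol) to give 3-[2-hydroxy-4,6-bis(triisopropylsilyloxy)phenyl]-1-[3-methoxy-5-(triisopropylsilyloxy)phenyl]propan-1-one F4. Noyori transfer hydrogenation with the same (R,R)-catalyst should give (1R)-3-[2-hydroxy-4,6-bis(triisopropylsilyloxy)phenyl]-1-[3-methoxy-5-(triisopropylsilyloxy)phenyl]propan-1-ol F5. Mitsunobu closure with inversion should give (2S)-2-[3-methoxy-5-(triisopropylsilyloxy)phenyl]-5,7-bis(triisopropylsilyloxy)chroman F6. NBS at −78 °C should then brominate C8 of the triply oxygenated ring A in preference to ring B, giving 24.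

Step 9 (dichloroketene cycloaddition). What may go wrong: ZnCl2-driven loss of silyl groups or acylation of ring A at C6, polymerisation of dichloroketene before it meets the alkyne, and 1,3-shift of chlorine in the product. The fallback is a keteniminium–alkyne [2+2] cycloaddition; it sets out from 11 and comes back at 15, passing by 14 and step 10. The keteniminium triflate generated from N,N-dimethylacetamide, Tf2O and 2,4,6-collidine in 1,2-dichloroethane at reflux should add to the alkyne with the same regiochemistry to give N-{3-[(2S)-8-bromo-5,7-bis(triisopropylsilyloxy)chroman-2-yl]cyclobut-2-en-1-ylidene}-N-methylmethanaminium triflate F1. Hydrolysis with aqueous NaHCO3 then gives 15 without zinc salts or acid chloride.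

Step 14 (C8 prenylation). What may go wrong: protonation of the hindered aryllithium back to the C8–H compound, oxygen-to-carbon silyl migration from the C7 silyl ether, or attack at the tertiary end of the allyl unit giving the reverse-prenyl isomer. The fallback is a palladium-catalysed Negishi coupling; it sets out from 24 and comes back at 28. (3-Methylbut-2-en-1-yl)zinc bromide F7 is made from 25 with Zn dust and LiCl in THF and coupled with 24 using Pd(OAc)2 and the biaryl phosphine CPhos in THF at rt. This known linear-selective allyl–aryl coupling avoids the aryllithium altogether.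

**Further compounds**

F1 | step 9 | N-{3-[(2S)-8-bromo-5,7-bis(triisopropylsilyloxy)chroman-2-yl]cyclobut-2-en-1-ylidene}-N-methylmethanaminium triflate | C[N+](C)=C1CC([C@@H]2CCc3c(O[Si](C(C)C)(C(C)C)C(C)C)cc(O[Si](C(C)C)(C(C)C)C(C)C)c(Br)c3O2)=C1.[O-]S(=O)(=O)C(F)(F)F
F2 | step 12 | (3-bromo-5-methoxyphenoxy)triisopropylsilane | COc1cc(Br)cc(O[Si](C(C)C)(C(C)C)C(C)C)c1
F3 | step 12 | [3-methoxy-5-(triisopropylsilyloxy)phenyl]lithium | COc1cc([Li])cc(O[Si](C(C)C)(C(C)C)C(C)C)c1
F4 | step 12 | 3-[2-hydroxy-4,6-bis(triisopropylsilyloxy)phenyl]-1-[3-methoxy-5-(triisopropylsilyloxy)phenyl]propan-1-one | COc1cc(O[Si](C(C)C)(C(C)C)C(C)C)cc(C(=O)CCc2c(O)cc(O[Si](C(C)C)(C(C)C)C(C)C)cc2O[Si](C(C)C)(C(C)C)C(C)C)c1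
F5 | step 12 | (1R)-3-[2-hydroxy-4,6-bis(triisopropylsilyloxy)phenyl]-1-[3-methoxy-5-(triisopropylsilyloxy)phenyl]propan-1-ol | COc1cc(O[Si](C(C)C)(C(C)C)C(C)C)cc([C@H](O)CCc2c(O)cc(O[Si](C(C)C)(C(C)C)C(C)C)cc2O[Si](C(C)C)(C(C)C)C(C)C)c1
F6 | step 12 | (2S)-2-[3-methoxy-5-(triisopropylsilyloxy)phenyl]-5,7-bis(triisopropylsilyloxy)chroman | COc1cc(O[Si](C(C)C)(C(C)C)C(C)C)cc([C@@H]2CCc3c(O[Si](C(C)C)(C(C)C)C(C)C)cc(O[Si](C(C)C)(C(C)C)C(C)C)cc3O2)c1
F7 | step 14 | (3-methylbut-2-en-1-yl)zinc bromide | CC(C)=CC[Zn]Br
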